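**Strategy.** Atoms are numbered as in the benzofuranone core (O1, C2, C3, C3a, C4 to C7, C7a). Everything rests on cutting C4–C5 and C3a–C7a together: the lactone oxygen O1 sits on the ring-fusion carbon C7a and the butenolide alkene C3=C3a is exocyclic to the cyclohexane ring, so the bicycle is the intramolecular Diels–Alder adduct of a dienyl allenoate. The precursor is the acyclic enol ester of acetylacetone with 4-methylpenta-2,3-dienoic acid, as its 2-silyloxy diene; the future lactone is the tether and the distal allene bond the dienophile. One operation closes the cyclohexane and butenolide rings and creates C7a; ketone reduction, resolution and palmitoylation finish the synthesis.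

Key step: step 3

Remark on the chemistry: the cycloaddition is not enantioselective. Compounds 8, 9 and 10 are racemates (their SMILES show the enantiomer that is carried on), and the single enantiomer is reached by the resolution in step 5. The wanted camphanate is to be identified by X-ray diffraction against the fixed camphanoyl configuration and by the sign of rotation of 13.

Step 1
Reactants: 1 3-methylbuta-1,2-diene
Product: 3 4-methylpenta-2,3-dienoic acid, via allenyllithium 2 (not isolated)
Conditions: n-BuLi, THF, −78 °C; CO2, −78 °C to rt; 1 M HCl
Reagents that add atoms: carbon dioxide, O=C=O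
Why: Lithiation–carboxylation: n-BuLi removes the terminal sp2 hydrogen of the 1,1-disubstituted allene and the allenyllithium should be carboxylated at the lithiated carbon, because the hindered CMe2 terminus disfavours the propargylic mode.

Step 2
Reactants: 3 4-methylpenta-2,3-dienoic acid; 4 pentane-2,4-dione (acetylacetone)
Product: 6 (E)-4-oxopent-2-en-2-yl 4-methylpenta-2,3-dienoate, via acid chloride 5 (not isolated)
Conditions: (COCl)2, DMF (cat.), CH2Cl2, 0 °C to rt, concentrate; 4, Et3N, CH2Cl2, −20 to 0 °C
Reagents that add atoms: none
Why: Acid chloride formation followed by O-acylation of a 1,3-diketone under non-chelating amine conditions should give the enol ester with the acyloxy group anti to the acetyl group (E), the geometry the cycloaddition needs; no stereocentre is formed.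

Step 3
Reactants: 6 (E)-4-oxopent-2-en-2-yl 4-methylpenta-2,3-dienoate
Product: 9 (±)-dehydrololiolide, via silyloxy diene 7 (not isolated), via silyl enol ether cycloadduct 8 (not isolated)
Conditions: TBSOTf, i-Pr2NEt, CH2Cl2, −78 to 0 °C; ammonium salt removed, toluene (0.01 M), BHT (cat.), 80–100 °C; 1 M HCl, THF, 0 °C
Reagents that add atoms: none
Why: Silyl triflate/amine enolisation of the methyl ketone gives 2-silyloxy diene 7, whose E enol-ester oxygen lies outward on C7a like the ipso oxygen of an aryl allenoate, and on heating the diene C5=C6–C7=C7a adds to the distal C3a=C4 bond of the allenoate in a concerted intramolecular Diels–Alder reaction that forms C4–C5 and C3a–C7a together. The closest known reaction type is the Himbert arene/allene intramolecular Diels–Alder reaction of aryl allenecarboxylates, here with a non-aromatic, donor-substituted diene that has no aromaticity to lose. The cyclohexene ring closes as the [4+2] ring proper and the butenolide as the five-membered tether ring C7a–O1–C2–C3–C3a, the untouched C3=C3a π bond of the allene becoming the conjugated lactone alkene. C7a is the only stereocentre formed and, with no chiral element in 7, arises as a racemate that is resolved in step 5. The step needs site selectivity for the distal allene bond, secured by the short tether (addition to C3=C3a would require a four-membered lactone), and high dilution to suppress bimolecular addition to the activated proximal bond. Dilute acid finally hydrolyses silyl enol ether 8 to ketone 9 without base, so the β-acyloxy ketone does not open by retro-oxa-Michael elimination.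

Step 4
Reactants: 9 (±)-dehydrololiolide
Product: 10 (±)-loliolide
Conditions: LiBH(s-Bu)3 (L-Selectride), THF, −78 °C; AcOH
Reagents that add atoms: none
Why: Reduction of a cyclohexanone with a bulky trialkylborohydride: the two syn-axial methyl groups on C4 and C7a block the axial trajectory, so hydride should enter equatorially and give the axial C6 alcohol cis to the C7a methyl group (the loliolide relative configuration), while the β,β-disubstituted butenolide should not react at −78 °C.

Step 5
Reactants: 10 (±)-loliolide; 11 (1S,4R)-camphanic chloride
Product: 12 (6S,7aR)-loliolide (1S,4R)-camphanate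
Conditions: pyridine, DMAP (cat.), CH2Cl2, 0 °C to rt; separation of the two diastereomers by crystallisation or silica gel chromatography
Reagents that add atoms: none
Why: Classical resolution through diastereomeric esters: acylation with an enantiopure acid chloride that cannot racemise turns the racemate into two diastereomeric camphanates that should be separable, and the crystalline ester allows the absolute configuration at C6 and C7a to be checked.

Step 6
Reactants: 12 (6S,7aR)-loliolide (1S,4R)-camphanate
Product: 13 (−)-loliolide
Conditions: K2CO3, MeOH, rt
Reagents that add atoms: none
Why: Base-catalysed transesterification (methanolysis) should remove the camphanoyl group without touching a stereocentre; the tertiary conjugated lactone, if opened, recloses on neutralisation.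

Step 7
Reactants: 13 (−)-loliolide; 14 palmitoyl chloride
Product: 15 (−)-3-O-palmitoylloliolide
Conditions: pyridine, DMAP (cat.), CH2Cl2, rt
Reagents that add atoms: none
Why: DMAP-catalysed esterification of the secondary alcohol with an acid chloride should install the palmitate with retention at C6.

**Compound list**

1 | 3-methylbuta-1,2-diene | CC(C)=C=C | starting material
2 | (3-methylbuta-1,2-dien-1-yl)lithium | [Li]C=C=C(C)C | intermediate
3 | 4-methylpenta-2,3-dienoic acid | CC(C)=C=CC(=O)O | intermediate
4 | pentane-2,4-dione (acetylacetone) | CC(=O)CC(C)=O | starting material
5 | 4-methylpenta-2,3-dienoyl chloride | CC(C)=C=CC(=O)Cl | intermediate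
6 | (E)-4-oxopent-2-en-2-yl 4-methylpenta-2,3-dienoate | CC(=O)/C=C(\C)OC(=O)C=C=C(C)C | intermediate
7 | (E)-4-[(tert-butyldimethylsilyl)oxy]penta-2,4-dien-2-yl 4-methylpenta-2,3-dienoate | C=C(O[Si](C)(C)C(C)(C)C)/C=C(\C)OC(=O)C=C=C(C)C | intermediate
8 | rac-6-[(tert-butyldimethylsilyl)oxy]-4,4,7a-trimethyl-5,7a-dihydro-1-benzofuran-2(4H)-one (7aR enantiomer drawn) | CC(C)(C)[Si](C)(C)OC1=C[C@@]2(C)OC(=O)C=C2C(C)(C)C1 | intermediate
9 | (±)-dehydrololiolide, rac-4,4,7a-trimethyl-5,7a-dihydro-1-benzofuran-2,6(4H,7H)-dione (7aR enantiomer drawn) | O=C1CC(C)(C)C2=CC(=O)O[C@]2(C)C1 | intermediate
10 | (±)-loliolide, rac-(6S,7aR)-6-hydroxy-4,4,7a-trimethyl-5,6,7,7a-tetrahydro-1-benzofuran-2(4H)-one (6S,7aR enantiomer drawn) | O[C@H]1CC(C)(C)C2=CC(=O)O[C@]2(C)C1 | intermediate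
11 | (1S,4R)-camphanic chloride, (1S,4R)-4,7,7-trimethyl-3-oxo-2-oxabicyclo[2.2.1]heptane-1-carbonyl chloride | ClC(=O)[C@@]12CC[C@@](C)(C(=O)O1)C2(C)C | starting material
12 | (6S,7aR)-loliolide (1S,4R)-camphanate | O=C(O[C@H]1CC(C)(C)C2=CC(=O)O[C@]2(C)C1)[C@@]34CC[C@@](C)(C(=O)O3)C4(C)C | intermediate
13 | (−)-loliolide, (6S,7aR)-6-hydroxy-4,4,7a-trimethyl-5,6,7,7a-tetrahydro-1-benzofuran-2(4H)-one | O[C@H]1CC(C)(C)C2=CC(=O)O[C@]2(C)C1 | intermediate
14 | palmitoyl chloride (hexadecanoyl chloride) | CCCCCCCCCCCCCCCC(=O)Cl | starting material
15 | (−)-3-O-palmitoylloliolide, (6S,7aR)-4,4,7a-trimethyl-2-oxo-2,4,5,6,7,7a-hexahydro-1-benzofuran-6-yl hexadecanoate | CCCCCCCCCCCCCCCC(=O)O[C@H]1CC(C)(C)C2=CC(=O)O[C@]2(C)C1 | target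

Total step count: 7
Longest linear sequence: 7 steps (1 → 3 → 6 → 9 → 10 → 12 → 13 → 15)

**Steps most likely to fail**

Step 3. The ester tether has to adopt the lactone-like conformation and the diene the s-cis form with its inward C7a methyl group. At the temperature this needs, a 1,5-hydrogen shift from that methyl group, bimolecular Diels–Alder addition at the proximal allene bond, or loss of the silyl group before ring closure may outrun the cycloaddition. The fallback sets out from 6 and forms 7 as before. The two bonds are then made by a metal-templated, stepwise [4+2] at room temperature in place of the thermal pericyclic one. A cationic monovalent rhodium catalyst from [Rh(cod)Cl]2 and AgSbF6 in CH2Cl2 should bring about oxidative cyclisation of the diene with the distal allene bond and then reductive elimination, a known cycloaddition of tethered diene–allenes. It comes back to the route at 8, which is hydrolysed to 9 as in step 3.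

Step 2. C-acylation may compete with O-acylation, the Z enol ester (which cannot cyclise) may form, or the allenoyl chloride 5 may decompose under the amine base. The fallback sets out from 4, which oxalyl chloride and catalytic DMF convert into (E)-4-chloropent-3-en-2-one F1. The caesium salt of acid 3 (Cs2CO3, MeCN, rt) then displaces chloride by addition–elimination at the β-carbon. This avoids 5 and should deliver the thermodynamically preferred E enol ester 6, where the route is rejoined.

Step 5. The two flanks of C6 are sterically alike, so the diastereomeric camphanates may co-crystallise or co-elute, and acylation of the hindered axial alcohol may be slow. The fallback sets out from 10 and separates the enantiomers directly by preparative chromatography on a chiral stationary phase (amylose or cellulose tris(3,5-dimethylphenylcarbamate)), without derivatisation. It comes back to the route at 13, so steps 5 and 6 drop out.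

Further compounds
F0 | step 3 | none | none
F1 | step 2 | (E)-4-chloropent-3-en-2-one | CC(=O)/C=C(\C)Cl
F0 | step 5 | none | none
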